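The readings were generated by integration for substances that don't exist; noise was put on by code.

**Leftover Z.** At 80.0 min the zeta run still held 35.7% of Z and the theta run 0.3%, with D at 0.60 equiv against 2.4 equiv.

| setting | zeta | theta | gamma | flask |
|---|---|---|---|---|
| G | 20 mM (fed, over 3.0 min) | 20 mM (fed, over 3.0 min) | 20 mM (fed, over 3.0 min) | 20 mM (fed, over 3.0 min) |
| J | 1.8 equiv | 1.8 equiv | 3.6 equiv | 1.80 equiv |
| D | 0.60 equiv | 2.4 equiv | 1.2 equiv | 1.20 equiv |
| remark | run made earlier | run made earlier | run made earlier |  |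
| time |  |  |  | 1.5 h |

| run | time / min | Z / % | G / % |
|---|---|---|---|
| zeta | 1.50 | 7.9 | 36.4 |
| zeta | 4.00 | 43.9 | 35.7 |
| zeta | 8.00 | 59.6 | 5.9 |
| zeta | 15.0 | 55.5 | 1.2 |
| zeta | 30.0 | 44.5 | 0 |
| zeta | 80.0 | 35.7 | 0 |
| theta | 1.50 | 6.0 | 36.8 |
| theta | 4.00 | 24.4 | 36.4 |
| theta | 8.00 | 22.3 | 6.1 |
| theta | 15.0 | 7.9 | 0.7 |
| theta | 30.0 | 0.9 | 0 |
| theta | 80.0 | 0.3 | 0 |
| gamma | 1.50 | 9.0 | 37.2 |
| gamma | 4.00 | 41.5 | 36.4 |
| gamma | 12.0 | 40.1 | 0.8 |
| gamma | 30.0 | 15.6 | 0 |
| gamma | 80.0 | 2.9 | 0.3 |

(standard deviation of a reading: 0.5 percentage points)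

- percentages count the whole charge, also what has not yet gone in

- when, up to 1.5 h, the flask holds most Z
- the amount of Z, in percent of the G charged, at that time

**Bench rule.** G stood alike at 4.00 min in zeta and theta, 35.7% and 36.4%. So I took its own decay, read as 0.450 min⁻¹, as the rate-limiting step, and let what it gives share out at once between J and D. The rule of thumb says that Z follows the ratio of J to D. Zeta and gamma share that ratio, 3.00, and at 4.00 min they held 43.9% and 41.5%. I defined a split factor s, an apparent selectivity factor: the odds of Z against the rest of the G gone, divided by that ratio. Zeta's reading gave 0.717, so this flask should turn 51.8% of its reacted G into Z.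

**Its border.** At 30.0 min the same two runs held 44.5% and 15.6%, so the ratio stops serving there; gamma had twice the D of zeta, and twice the J too. Theta's fall, scaled to this flask's D, gave a pseudo-first-order loss of Z of 0.0741 min⁻¹. Setting gain against loss, with cZ taken as the share times the G gone, the share cancels and cG at the peak is 14.1%. I committed to 44.5% of Z at 0.101 h.

**The flask.** The forecast said 43% at 0.12 h, from “Formation matches loss near 7 min”. The flask gave 43.1% at 0.113 h.

    G → L (k = 0.00720 s⁻¹)
    J + L → Z (k = 1.82 M⁻¹ s⁻¹)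
    D + L → Q (k = 1.16 M⁻¹ s⁻¹)
    D + Z → X (k = 0.0816 M⁻¹ s⁻¹)
    G + Z → E (k = 0.0331 M⁻¹ s⁻¹)

**What stood.** In the flask at 0.0538 h, L had a half-life of 0.21 min against J, while Z had 0.11 h against D, far longer. With 10.2% of G left in the flask at the best time, the share from s gives 46.5% of Z, more than the flask's 43.1%.

**Second flask.** For a neighbour flask, the same recipe with 0.720 equiv of D, s gives a share of 64.2%, cG at the peak comes to 8.99%, and my reckoned peak is 58.4% of Z. The computed peak of that neighbour flask is 56.0%.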